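## Retrosynthetic overview

- The target comes from the hexol by acetylation of the two primary hydroxyls. 5α-H and 6α-OH come from α-face hydroboration of a 4α-hydroxy-5-ene, 10α-OH from hydride opening of a 9α,10α-epoxide, and the C11 carbinol from double addition of a benzyloxymethyl organometallic to a C11 methyl ester.
- The 4α-hydroxy-5-ene comes from a radical 1,3-transposition (epoxide fragmentation) of a 4α,5α-epoxy-6-ol.
- The seven-membered ring (formed second) comes from ring-closing metathesis of an allyl and an isopropenyl group, giving C9=C10.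
- The key C6–C7 bond comes from an intermolecular Evans boron aldol between a cyclopentane α,β-epoxy aldehyde and N-pent-4-enoyl oxazolidinone, which sets C7.
- The five-membered ring (formed first) comes from intramolecular aldol condensation of the keto aldehyde from (+)-limonene oxide (C1 from the chiral pool), followed by Sharpless epoxidation (C4, C5).

Assumption: guaiane numbering is used for the bicyclic compounds (C1/C5 ring fusion, C4 and C10 methyl carbinols, C6 secondary carbinol, C7 side-chain carbon, C11 side-chain carbinol, C12/C13 its CH2O arms); α is the face of H-1 and H-5 of the target.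

## Route

Step 1
Reactants: 1 (+)-limonene 1,2-oxide
Product: 3 (3R)-6-oxo-3-(prop-1-en-2-yl)heptanal, via limonene-1,2-diol 2 (not isolated)
Conditions: H5IO6 (1.1 equiv), THF/H2O, 0 °C to rt
Reagents that add atoms: water, O
Why: Acid-promoted epoxide hydrolysis followed by periodate glycol cleavage (Malaprade reaction) opens the cyclohexane to the keto aldehyde and leaves the isopropenyl group and the stereocentre (later C1) untouched.

Step 2
Reactants: 3 (3R)-6-oxo-3-(prop-1-en-2-yl)heptanal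
Product: 5 (5S)-2-methyl-5-(prop-1-en-2-yl)cyclopent-1-ene-1-carbaldehyde, via aldol ketol 4 (not isolated)
Conditions: piperidine (0.2 equiv), AcOH (0.2 equiv), benzene, reflux, Dean–Stark
Reagents that add atoms: none
Why: Enamine-mediated intramolecular aldol condensation (aldehyde α-carbon onto the methyl ketone, 5-enolexo) closes the five-membered ring as the tetrasubstituted enal, and the remaining stereocentre is not enolisable.

Step 3
Reactants: 5 (5S)-2-methyl-5-(prop-1-en-2-yl)cyclopent-1-ene-1-carbaldehyde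
Product: 6 [(5S)-2-methyl-5-(prop-1-en-2-yl)cyclopent-1-en-1-yl]methanol
Conditions: NaBH4, CeCl3·7H2O, MeOH, 0 °C
Reagents that add atoms: none
Why: Luche reduction gives selective 1,2-reduction of the enal to the primary allylic alcohol needed for directed epoxidation.

Step 4
Reactants: 6 [(5S)-2-methyl-5-(prop-1-en-2-yl)cyclopent-1-en-1-yl]methanol
Product: 7 [(1R,2S,5R)-5-methyl-2-(prop-1-en-2-yl)-6-oxabicyclo[3.1.0]hexan-1-yl]methanol
Conditions: Ti(OiPr)4 (10 mol%), D-(−)-diethyl tartrate (12 mol%), t-BuOOH (2 equiv), 4 Å molecular sieves, CH2Cl2, −20 °C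
Reagents that add atoms: tert-butyl hydroperoxide, CC(C)(C)OO
Why: Sharpless asymmetric epoxidation with the D-tartrate ligand delivers oxygen to the α-face, which is also the face anti to the isopropenyl group (matched case), so C4 and C5 are set as the 4α,5α-epoxide and the isopropenyl alkene is not touched.

Step 5
Reactants: 7 [(1R,2S,5R)-5-methyl-2-(prop-1-en-2-yl)-6-oxabicyclo[3.1.0]hexan-1-yl]methanol
Product: 8 (1S,2S,5R)-5-methyl-2-(prop-1-en-2-yl)-6-oxabicyclo[3.1.0]hexane-1-carbaldehyde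
Conditions: Dess–Martin periodinane, pyridine, CH2Cl2, 0 °C to rt
Reagents that add atoms: none
Why: Dess–Martin oxidation gives the α,β-epoxy aldehyde, which has a quaternary α-carbon and therefore cannot enolise or epimerise.

Step 6
Reactants: 9 (4R)-4-benzyl-1,3-oxazolidin-2-one; 10 pent-4-enoyl chloride
Product: 11 (4R)-4-benzyl-3-(pent-4-enoyl)-1,3-oxazolidin-2-one
Conditions: n-BuLi, THF, −78 °C; then 10, −78 to 0 °C
Reagents that add atoms: none
Why: N-Acylation of the lithiated oxazolidinone with the acid chloride gives the Evans imide.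

Step 7
Reactants: 8 (1S,2S,5R)-5-methyl-2-(prop-1-en-2-yl)-6-oxabicyclo[3.1.0]hexane-1-carbaldehyde; 11 (4R)-4-benzyl-3-(pent-4-enoyl)-1,3-oxazolidin-2-one
Product: 13 (4R)-4-benzyl-3-{(2R)-2-[(R)-hydroxy{(1R,2S,5R)-5-methyl-2-(prop-1-en-2-yl)-6-oxabicyclo[3.1.0]hexan-1-yl}methyl]pent-4-enoyl}-1,3-oxazolidin-2-one, via Z-dibutylboron enolate 12 (not isolated)
Conditions: 11, Bu2BOTf (1.1 equiv), i-Pr2NEt (1.2 equiv), CH2Cl2, −78 to 0 °C; then 8, −78 to 0 °C; pH 7 buffer, MeOH, H2O2, 0 °C
Reagents that add atoms: none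
Why: Evans syn-aldol addition of the Z-boron enolate through a Zimmerman–Traxler chair joins the two fragments at C6–C7, with the (R)-benzyl auxiliary fixing C7 as R; the C6 carbinol centre formed with it is erased in step 12, so only the auxiliary-controlled centre matters.

Step 8
Reactants: 13 the aldol adduct
Product: 14 methyl (2R)-2-[(R)-hydroxy{(1R,2S,5R)-5-methyl-2-(prop-1-en-2-yl)-6-oxabicyclo[3.1.0]hexan-1-yl}methyl]pent-4-enoate
Conditions: MeMgBr (1.5 equiv), MeOH, CH2Cl2, 0 °C
Reagents that add atoms: methanol, CO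
Why: Transesterification with bromomagnesium methoxide cleaves the exocyclic imide carbonyl, the magnesium chelate suppressing retro-aldol, and frees the auxiliary for recovery.

Step 9
Reactants: 14 the hydroxy ester diene
Product: 15 methyl (1S,4R,5R,6R,7R)-4,5-epoxy-6-hydroxy-12,13-dinorguai-9-en-11-oate
Conditions: second-generation Grubbs catalyst (5 mol%), toluene (0.005 M), 80 °C
Reagents that add atoms: none
Why: Ring-closing metathesis of the allyl and isopropenyl groups, which sit cis on the cyclopentane (both anti to the epoxide), closes the seven-membered ring as the trisubstituted C9=C10 alkene.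

Step 10
Reactants: 15 the bicyclic epoxy alkene
Product: 16 methyl (1S,4R,5R,6R,7R,9R,10S)-4,5:9,10-diepoxy-6-hydroxy-12,13-dinorguaian-11-oate
Conditions: dimethyldioxirane, acetone, 0 °C
Reagents that add atoms: dimethyldioxirane, CC1(C)OO1
Why: Electrophilic epoxidation of the only alkene occurs from the convex α-face, syn to H-1 and away from the cyclopentane methylene C2 and the β-substituents at C6 and C7, which sets the C10 oxygen as α.

Step 11
Reactants: 16 the diepoxy alcohol
Product: 17 methyl (1S,4R,5R,6R,7R,9R,10S)-4,5:9,10-diepoxy-6-[(1H-imidazol-1-ylcarbonothioyl)oxy]-12,13-dinorguaian-11-oate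
Conditions: 1,1'-thiocarbonyldiimidazole (3 equiv), DMAP (0.2 equiv), ClCH2CH2Cl, 70 °C
Reagents that add atoms: 1,1'-thiocarbonyldiimidazole, S=C(n1ccnc1)n1ccnc1
Why: Thioacylation of the only free hydroxyl gives the thiocarbonylimidazolide needed for Barton–McCombie-type radical generation.

Step 12
Reactants: 17 the thiocarbonylimidazolide
Product: 18 methyl (1R,4R,7R,9R,10S)-9,10-epoxy-4-hydroxy-12,13-dinorguai-5-en-11-oate
Conditions: Bu3SnH (5 equiv, 0.5 M), Et3B (0.2 equiv), air, benzene, rt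
Reagents that add atoms: none
Why: Barton–McCombie C6–O homolysis gives a C6 radical that opens the adjacent epoxide (epoxycarbinyl radical fragmentation) and the resulting alkoxyl radical is reduced by the excess stannane, so the oxygen stays on C4 with its α-configuration and the C5=C6 alkene is formed.

Step 13
Reactants: 18 the hydroxy alkene ester
Product: 19 (1R,4R,7R,9R,10S)-12,13-bis(benzyloxy)-9,10-epoxyguai-5-ene-4,11-diol
Conditions: BnOCH2SnBu3 (4 equiv), n-BuLi, THF, −78 °C; CeCl3, −78 °C; then 18, −78 to −40 °C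
Reagents that add atoms: tributyl[(benzyloxy)methyl]stannane, CCCC[Sn](CCCC)(CCCC)COCc1ccccc1
Why: Double 1,2-addition of the weakly basic organocerium reagent to the methyl ester builds the C11 carbinol with both oxygenated arms without deprotonating the allylic C7–H, and C11 is not a stereocentre.

Step 14
Reactants: 19 the epoxy diol
Product: 20 (1R,4R,7R,10R)-12,13-bis(benzyloxy)guai-5-ene-4,10,11-triol
Conditions: LiEt3BH (5 equiv), THF, 0 °C to rt
Reagents that add atoms: none
Why: SN2 hydride opening of the trisubstituted epoxide at the less hindered C9 leaves the C10–O bond intact and gives the 10α-tertiary alcohol.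

Step 15
Reactants: 20 the triol alkene
Product: 22 (1R,4R,5S,6S,7R,10R)-12,13-bis(benzyloxy)guaiane-4,6,10,11-tetrol, via C6-alkylborane 21 (not isolated)
Conditions: BH3·THF (6 equiv), THF, 0 °C to rt; then NaOH, H2O2, 0 °C to rt
Reagents that add atoms: hydrogen peroxide, OO
Why: Hydroboration–oxidation adds H and B syn from the α-face, anti to the 4β-methyl group and the bulky 7β-side chain, with boron at the less substituted C6, which sets the cis ring fusion (5α-H) and the 6α-hydroxyl.

Step 16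
Reactants: 22 the bis-benzyl ether tetrol
Product: 23 (1R,4R,5S,6S,7R,10R)-guaiane-4,6,10,11,12,13-hexol
Conditions: H2 (1 atm), Pd(OH)2/C, EtOH, rt
Reagents that add atoms: none
Why: Catalytic hydrogenolysis removes both benzyl ethers under neutral conditions.

Step 17
Reactants: 23 the hexol
Product: 24 (1R,4R,5S,6S,7R,10R)-4,6,10,11-tetrahydroxyguaiane-12,13-diyl diacetate (CNP0179913.1)
Conditions: Ac2O (2.2 equiv), 2,4,6-collidine, CH2Cl2, −20 to 0 °C
Reagents that add atoms: acetic anhydride, CC(=O)OC(C)=O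
Why: Kinetically selective acylation of the two primary hydroxyls leaves the hindered secondary and the three tertiary hydroxyls free.

## Compound list

1 | (+)-limonene 1,2-oxide, (4R)-1-methyl-4-(prop-1-en-2-yl)-7-oxabicyclo[4.1.0]heptane (cis/trans mixture at the epoxide) | CC12OC1C[C@@H](CC2)C(C)=C | starting material
2 | (4R)-1-methyl-4-(prop-1-en-2-yl)cyclohexane-1,2-diol (limonene-1,2-diol) | CC1(O)C(O)C[C@@H](CC1)C(C)=C | intermediate
3 | (3R)-6-oxo-3-(prop-1-en-2-yl)heptanal | O=CC[C@@H](CCC(C)=O)C(C)=C | intermediate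
4 | (5R)-2-hydroxy-2-methyl-5-(prop-1-en-2-yl)cyclopentane-1-carbaldehyde (aldol ketol, mixture at C1 and C2) | O=CC1C(C)(O)CC[C@H]1C(C)=C | intermediate
5 | (5S)-2-methyl-5-(prop-1-en-2-yl)cyclopent-1-ene-1-carbaldehyde | O=CC1=C(C)CC[C@H]1C(C)=C | intermediate
6 | [(5S)-2-methyl-5-(prop-1-en-2-yl)cyclopent-1-en-1-yl]methanol | OCC1=C(C)CC[C@H]1C(C)=C | intermediate
7 | [(1R,2S,5R)-5-methyl-2-(prop-1-en-2-yl)-6-oxabicyclo[3.1.0]hexan-1-yl]methanol (epoxide anti to isopropenyl) | OC[C@@]12O[C@]1(C)CC[C@H]2C(C)=C | intermediate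
8 | (1S,2S,5R)-5-methyl-2-(prop-1-en-2-yl)-6-oxabicyclo[3.1.0]hexane-1-carbaldehyde | O=C[C@@]12O[C@]1(C)CC[C@H]2C(C)=C | intermediate
9 | (4R)-4-benzyl-1,3-oxazolidin-2-one | O=C1N[C@H](Cc2ccccc2)CO1 | starting material
10 | pent-4-enoyl chloride | C=CCCC(Cl)=O | starting material
11 | (4R)-4-benzyl-3-(pent-4-enoyl)-1,3-oxazolidin-2-one | O=C1OC[C@@H](Cc2ccccc2)N1C(=O)CCC=C | intermediate
12 | Z-dibutylboron enolate of 11, (4R)-4-benzyl-3-[(1Z)-1-(dibutylboranyloxy)penta-1,4-dien-1-yl]-1,3-oxazolidin-2-one | O=C1OC[C@@H](Cc2ccccc2)N1/C(OB(CCCC)CCCC)=C/CC=C | intermediate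
13 | (4R)-4-benzyl-3-{(2R)-2-[(R)-hydroxy{(1R,2S,5R)-5-methyl-2-(prop-1-en-2-yl)-6-oxabicyclo[3.1.0]hexan-1-yl}methyl]pent-4-enoyl}-1,3-oxazolidin-2-one (Evans syn-aldol adduct) | O=C1OC[C@@H](Cc2ccccc2)N1C(=O)[C@H](CC=C)[C@@H](O)[C@@]34O[C@]3(C)CC[C@H]4C(C)=C | intermediate
14 | methyl (2R)-2-[(R)-hydroxy{(1R,2S,5R)-5-methyl-2-(prop-1-en-2-yl)-6-oxabicyclo[3.1.0]hexan-1-yl}methyl]pent-4-enoate | COC(=O)[C@H](CC=C)[C@@H](O)[C@@]12O[C@]1(C)CC[C@H]2C(C)=C | intermediate
15 | methyl (1S,4R,5R,6R,7R)-4,5-epoxy-6-hydroxy-12,13-dinorguai-9-en-11-oate (4α,5α-epoxide, 6β-OH, 1α-H, 7α-H) | COC(=O)[C@@H]1CC=C(C)[C@@H]2CC[C@@]4(C)O[C@@]24[C@@H]1O | intermediate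
16 | methyl (1S,4R,5R,6R,7R,9R,10S)-4,5:9,10-diepoxy-6-hydroxy-12,13-dinorguaian-11-oate (both epoxides α, 6β-OH) | COC(=O)[C@@H]1C[C@H]3O[C@@]3(C)[C@@H]2CC[C@@]4(C)O[C@@]24[C@@H]1O | intermediate
17 | methyl (1S,4R,5R,6R,7R,9R,10S)-4,5:9,10-diepoxy-6-[(1H-imidazol-1-ylcarbonothioyl)oxy]-12,13-dinorguaian-11-oate | COC(=O)[C@@H]1C[C@H]3O[C@@]3(C)[C@@H]2CC[C@@]4(C)O[C@@]24[C@@H]1OC(=S)n5ccnc5 | intermediate
18 | methyl (1R,4R,7R,9R,10S)-9,10-epoxy-4-hydroxy-12,13-dinorguai-5-en-11-oate (4α-OH, 9α,10α-epoxide) | COC(=O)[C@@H]1C[C@H]3O[C@@]3(C)[C@@H]2CC[C@@](C)(O)C2=C1 | intermediate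
19 | (1R,4R,7R,9R,10S)-12,13-bis(benzyloxy)-9,10-epoxyguai-5-ene-4,11-diol | OC(COCc6ccccc6)(COCc7ccccc7)[C@@H]1C[C@H]3O[C@@]3(C)[C@@H]2CC[C@@](C)(O)C2=C1 | intermediate
20 | (1R,4R,7R,10R)-12,13-bis(benzyloxy)guai-5-ene-4,10,11-triol (4α-OH, 10α-OH) | OC(COCc6ccccc6)(COCc7ccccc7)[C@@H]1CC[C@@](C)(O)[C@@H]2CC[C@@](C)(O)C2=C1 | intermediate
21 | C6-alkylborane from 20: 6α-boranyl, 5α-H (hydroxyls drawn free; in the flask they are borate esters) | OC(COCc6ccccc6)(COCc7ccccc7)[C@@H]1CC[C@@](C)(O)[C@@H]2CC[C@@](C)(O)[C@@H]2[C@H]1B | intermediate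
22 | (1R,4R,5S,6S,7R,10R)-12,13-bis(benzyloxy)guaiane-4,6,10,11-tetrol | OC(COCc6ccccc6)(COCc7ccccc7)[C@@H]1CC[C@@](C)(O)[C@@H]2CC[C@@](C)(O)[C@@H]2[C@H]1O | intermediate
23 | (1R,4R,5S,6S,7R,10R)-guaiane-4,6,10,11,12,13-hexol | OCC(O)(CO)[C@@H]1CC[C@@](C)(O)[C@@H]2CC[C@@](C)(O)[C@@H]2[C@H]1O | intermediate
24 | (1R,4R,5S,6S,7R,10R)-4,6,10,11-tetrahydroxyguaiane-12,13-diyl diacetate (CNP0179913.1) | CC(=O)OCC(O)(COC(C)=O)[C@@H]1CC[C@@](C)(O)[C@@H]2CC[C@@](C)(O)[C@@H]2[C@H]1O | target

## Step count and risk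

Total step count: 17. Longest linear sequence: 16 steps (steps 1–5 and 7–17, from 1 to 24); step 6 is the only side branch.

Three steps most likely to fail:

Step 10, facial selectivity of the C9=C10 epoxidation. The 6β-hydroxyl sits across the ring and could hydrogen-bond the oxidant onto the β-face, against the steric preference. The fallback sets out from 15: Et3SiOTf and 2,6-lutidine (CH2Cl2, −78 °C) give the triethylsilyl ether F1, which has no hydrogen-bond donor and extra bulk on the β-face. mCPBA/NaHCO3 (CH2Cl2, 0 °C) then gives the 9α,10α-epoxy silyl ether F2, and Bu4NF (THF, 0 °C) removes the silyl group, so the fallback comes back to the route at 16.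

Step 12, radical epoxide fragmentation. The tertiary cyclopentyl alkoxyl radical can undergo β-scission (ring opening) before the stannane reduces it, and the thiocarbonyl derivative sits on a very hindered carbinol. The fallback sets out from 16 and replaces the radical transposition with an ionic one. The ester is first converted with BnOCH2SnBu3/n-BuLi/CeCl3 (THF, −78 °C) into the bis(benzyloxymethyl) diepoxy diol F3. Dess–Martin oxidation of its only secondary hydroxyl gives the α,β-epoxy ketone F4. A Wharton transposition (N2H4·H2O, catalytic AcOH, MeOH, 0 °C to rt) then gives the 4α-hydroxy-5-ene directly, so the fallback comes back to the route at 19 and makes steps 11–13 unnecessary.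

Step 13, double addition to a hindered ester that carries an acidic allylic α-hydrogen. Enolisation or a stop at the ketone stage is possible. The fallback sets out from 18 and builds C11 in two separate additions. MeNH(OMe)·HCl with i-PrMgCl (THF, −20 °C) gives the Weinreb amide F5. One benzyloxymethyl unit is added with BnOCH2Li (THF, −78 °C), where the chelated tetrahedral intermediate stops the reaction at the benzyloxymethyl ketone F6. A second BnOCH2Li/CeCl3 addition to this much more electrophilic ketone (−78 °C) comes back to the route at 19.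

## Further compounds

F1 | step 10 | methyl 4α,5α-epoxy-6β-(triethylsilyloxy)-12,13-dinorguai-9-en-11-oate (triethylsilyl ether of 15) | COC(=O)[C@@H]1CC=C(C)[C@@H]2CC[C@@]4(C)O[C@@]24[C@@H]1O[Si](CC)(CC)CC
F2 | step 10 | methyl 4α,5α:9α,10α-diepoxy-6β-(triethylsilyloxy)-12,13-dinorguaian-11-oate (triethylsilyl ether of 16) | COC(=O)[C@@H]1C[C@H]3O[C@@]3(C)[C@@H]2CC[C@@]4(C)O[C@@]24[C@@H]1O[Si](CC)(CC)CC
F3 | step 12 | 12,13-bis(benzyloxy)-4α,5α:9α,10α-diepoxyguaiane-6β,11-diol | OC(COCc6ccccc6)(COCc7ccccc7)[C@@H]1C[C@H]3O[C@@]3(C)[C@@H]2CC[C@@]4(C)O[C@@]24[C@@H]1O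
F4 | step 12 | 12,13-bis(benzyloxy)-4α,5α:9α,10α-diepoxy-11-hydroxyguaian-6-one | OC(COCc6ccccc6)(COCc7ccccc7)[C@@H]1C[C@H]3O[C@@]3(C)[C@@H]2CC[C@@]4(C)O[C@@]24C1=O
F5 | step 13 | 9α,10α-epoxy-4α-hydroxy-N-methoxy-N-methyl-12,13-dinorguai-5-en-11-amide (Weinreb amide of 18) | CON(C)C(=O)[C@@H]1C[C@H]3O[C@@]3(C)[C@@H]2CC[C@@](C)(O)C2=C1
F6 | step 13 | 12-(benzyloxy)-9α,10α-epoxy-4α-hydroxy-13-norguai-5-en-11-one | O=C(COCc6ccccc6)[C@@H]1C[C@H]3O[C@@]3(C)[C@@H]2CC[C@@](C)(O)C2=C1
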